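Ring B of the aryltetralin is cut across C4–C3 and C1–C2, back to a hydroxy-o-quinodimethane spanning C4–C4a=C8a–C1 and an (E)-enediol C2=C3. The trans 2,3-diol with trans carboxyl and hydroxymethyl groups is the imprint of a dihydroxyfumarate. It is locked as a menthone-derived spiro-1,3-dioxin-4-one that ties O-2 to the C-3 carbonyl carbon and so differentiates the two carboxyls. A photoenolisation/Diels–Alder reaction of a 2-benzylbenzaldehyde with this chiral dienophile forms both bonds and the stereocentres C1, C2 and C3 at once. The extra benzylic 4-OH, para to the C7 oxygen, is then removed by ionic hydrogenation.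

Key step: step 6

Remark on the chemistry: the target is read as the (1S,2S,3R)-acid (aryl at C1 cis to 2-OH, 2,3-diol trans); the tetralin numbering of the target is used for all ring-B intermediates, and compounds 1, 3, 7, 8 and 10 are taken as commercial.

Step 1
Reactants: 1 2-bromo-4-hydroxy-5-methoxybenzaldehyde (6-bromovanillin)
Product: 2 4-(benzyloxy)-2-bromo-5-methoxybenzaldehyde
Conditions: BnBr, K2CO3, DMF, 25 °C
Reagents that add atoms: benzyl bromide, BrCc1ccccc1
Why: Williamson etherification of the phenoxide with benzyl bromide; the aldehyde and the aryl bromide are inert under these conditions.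

Step 2
Reactants: 3 [3,4,5-tris(benzyloxy)phenyl]methanol
Product: 4 1,2,3-tris(benzyloxy)-5-(chloromethyl)benzene
Conditions: SOCl2, cat. DMF, CH2Cl2, 0 °C
Reagents that add atoms: thionyl chloride, O=S(Cl)Cl
Why: Deoxychlorination of a primary benzylic alcohol through its chlorosulfite; the aryl benzyl ethers tolerate the brief, cold acidic conditions.

Step 3
Reactants: 2 4-(benzyloxy)-2-bromo-5-methoxybenzaldehyde, 4 1,2,3-tris(benzyloxy)-5-(chloromethyl)benzene
Product: 6 4-(benzyloxy)-5-methoxy-2-{[3,4,5-tris(benzyloxy)phenyl]methyl}benzaldehyde, via benzylzinc chloride 5 (not isolated)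
Conditions: 4, Zn dust, LiCl, THF, 25 °C; then 2, Pd(OAc)2 (2 mol %), SPhos (4 mol %), THF, 25 °C, slow addition of the zinc reagent
Reagents that add atoms: none
Why: Negishi cross-coupling: zinc inserts into the benzylic C–Cl bond to give 5, which transmetalates to the arylpalladium bromide from 2 (oxidative addition helped by the ortho formyl group) faster than it adds to the aldehyde, and reductive elimination gives the diarylmethane.

Step 4
Reactants: 7 tert-butyl 2-(benzyloxy)acetate, 8 dibenzyl oxalate
Product: 9 4-benzyl 1-tert-butyl 2-(benzyloxy)-3-oxobutanedioate (largely enolised)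
Conditions: LiN(iPr)2, THF, −78 °C; then 8, −78 → 0 °C; aq. HCl work-up
Reagents that add atoms: none
Why: Crossed Claisen condensation of the glycolate ester enolate with the non-enolisable oxalate diester, driven by deprotonation of the acidic product; no stereocentre is retained because the product enolises.

Step 5
Reactants: 9 4-benzyl 1-tert-butyl 2-(benzyloxy)-3-oxobutanedioate, 10 (−)-menthone
Product: 11 benzyl (6R,7S,10R)-3-(benzyloxy)-10-methyl-4-oxo-7-(propan-2-yl)-1,5-dioxaspiro[5.5]undec-2-ene-2-carboxylate
Conditions: (CF3CO)2O, CF3CO2H, 0 → 25 °C; chromatographic separation of the two spiro epimers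
Reagents that add atoms: none
Why: Acid-mediated dioxinone formation (the enolised β-keto acid, freed from its tert-butyl ester, is acetalised by the ketone under dehydration by the anhydride) should give both epimers at the new spiro acetal carbon, and the (6R)-epimer, with the enol-ether oxygen O1 axial on the menthane chair, is isolated; the menthane stereocentres come from 10.

Step 6
Reactants: 6 4-(benzyloxy)-5-methoxy-2-{[3,4,5-tris(benzyloxy)phenyl]methyl}benzaldehyde, 11 the (6R)-spiro-dioxinone
Product: 13 cis-fused spiro-dioxanone cycloadduct with (1S,2S,3S,4R)-tetralin core, via photoenol 12 (not isolated)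
Conditions: hν (365 nm), degassed toluene, 20 °C, 6 (1.5 equiv), 11 (1.0 equiv), 0.05 M
Reagents that add atoms: none
Why: Excitation of aldehyde 6 should trigger a 1,5-hydrogen transfer from the doubly benzylic CH2 to the carbonyl oxygen and give the (E,E)-hydroxy-o-quinodimethane 12 (OH and aryl both outward), which is trapped by the C5=C6 bond of dioxinone 11 in a thermal suprafacial [4+2] cycloaddition (photoenolisation/Diels–Alder reaction; the closest known type is the trapping of photoenols of o-benzyl- and o-methylbenzaldehydes by cyclic enones and enoates). Ring B is closed by an intermolecular [4+2] annulation that forms C4–C3 and C1–C2 in one concerted, asynchronous step and leaves the dioxanone cis-fused. The trans relation of the two oxygens and of the two carbonyl carbons at C2/C3 is carried over from the ring-locked (E)-enediol geometry of 11, while C1 and C4 follow from the outward aryl and OH groups combined with the ring-endo transition state, in which the enol OH is hydrogen-bonded to the ring carbonyl, so that aryl, 4-OH, O-2 and the C-3 carbonyl carbon sit on one face. Absolute configuration is set by the spiro-menthane: the diene should add to the dioxinone face turned away from the isopropyl-bearing ring carbon, which for the (6R)-epimer gives (2S,3S) and hence (1S,4R). The step needs regioselectivity (aryl-bearing terminus to C6 of 11, carbinol terminus to C5), which the donor OH of the diene and the polarisation of the ring enoate (electrophilic at C6) should secure, and it needs the tetrasubstituted dienophile to intercept 12, whose reversion to 6 is harmless because 6 is simply re-excited.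

Step 7
Reactants: 13 the (1S,2S,3S,4R)-cycloadduct
Product: 14 the (1S,2S,3S)-4-deoxy cycloadduct
Conditions: Et3SiH, CF3CO2H, CH2Cl2, −20 → 0 °C
Reagents that add atoms: none
Why: Ionic hydrogenation: the acid ionises the C4 carbinol to a benzylic cation stabilised by the para 7-benzyloxy group and the silane delivers hydride, so C4 becomes CH2 with no stereochemical issue while the acylal (itself formed in this acid) and the benzyl ethers survive.

Step 8
Reactants: 14 the (1S,2S,3S)-4-deoxy cycloadduct
Product: 15 2-benzyl hydrogen (1S,2S,3S)-3,7-bis(benzyloxy)-2-hydroxy-6-methoxy-1-[3,4,5-tris(benzyloxy)phenyl]-1,2,3,4-tetrahydronaphthalene-2,3-dicarboxylate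
Conditions: 2 M aq. HCl, THF, 40 °C
Reagents that add atoms: none
Why: Acid-catalysed acylal hydrolysis: ionisation at the ketone-derived acetal carbon and capture of the oxocarbenium ion by water should release menthone (which takes up the water oxygen) and unmask the C3 carboxylic acid and the tertiary 2-OH without touching the benzyl ester, the benzyl ethers or any stereocentre.

Step 9
Reactants: 15 the C3 carboxylic acid
Product: 16 benzyl (1S,2S,3R)-3,7-bis(benzyloxy)-2-hydroxy-3-(hydroxymethyl)-6-methoxy-1-[3,4,5-tris(benzyloxy)phenyl]-1,2,3,4-tetrahydronaphthalene-2-carboxylate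
Conditions: BH3·THF, THF, 0 → 25 °C; MeOH quench
Reagents that add atoms: none
Why: Chemoselective borane reduction of a carboxylic acid: the acyloxyborane is reduced far faster than the hindered benzyl ester, so the C3 carboxyl becomes the hydroxymethyl group with C3 untouched.

Step 10
Reactants: 16 the hexabenzyl-protected hydroxymethyl ester
Product: 17 (1S,2S,3R)-2,3,7-trihydroxy-3-(hydroxymethyl)-6-methoxy-1-(3,4,5-trihydroxyphenyl)-1,2,3,4-tetrahydronaphthalene-2-carboxylic acid
Conditions: H2 (1 atm), Pd(OH)2/C, MeOH/THF, 25 °C; filtration and concentration under argon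
Reagents that add atoms: none
Why: Catalytic hydrogenolysis should cleave the four aryl benzyl ethers, the tertiary benzyl ether at C3 and the benzyl ester at C2 under neutral conditions, leaving the three stereocentres untouched.

Compound list
1 | 2-bromo-4-hydroxy-5-methoxybenzaldehyde (6-bromovanillin) | COc1cc(C=O)c(Br)cc1O | starting material
2 | 4-(benzyloxy)-2-bromo-5-methoxybenzaldehyde | COc1cc(C=O)c(Br)cc1OCc1ccccc1 | intermediate
3 | [3,4,5-tris(benzyloxy)phenyl]methanol | OCc1cc(OCc2ccccc2)c(OCc2ccccc2)c(OCc2ccccc2)c1 | starting material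
4 | 1,2,3-tris(benzyloxy)-5-(chloromethyl)benzene | ClCc1cc(OCc2ccccc2)c(OCc2ccccc2)c(OCc2ccccc2)c1 | intermediate
5 | [3,4,5-tris(benzyloxy)benzyl]zinc chloride | Cl[Zn]Cc1cc(OCc2ccccc2)c(OCc2ccccc2)c(OCc2ccccc2)c1 | intermediate (not isolated)
6 | 4-(benzyloxy)-5-methoxy-2-{[3,4,5-tris(benzyloxy)phenyl]methyl}benzaldehyde | COc1cc(C=O)c(Cc2cc(OCc3ccccc3)c(OCc3ccccc3)c(OCc3ccccc3)c2)cc1OCc1ccccc1 | intermediate
7 | tert-butyl 2-(benzyloxy)acetate | CC(C)(C)OC(=O)COCc1ccccc1 | starting material
8 | dibenzyl oxalate | O=C(OCc1ccccc1)C(=O)OCc1ccccc1 | starting material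
9 | 4-benzyl 1-tert-butyl 2-(benzyloxy)-3-oxobutanedioate | CC(C)(C)OC(=O)C(OCc1ccccc1)C(=O)C(=O)OCc1ccccc1 | intermediate
10 | (−)-menthone, (2S,5R)-5-methyl-2-(propan-2-yl)cyclohexan-1-one | CC(C)[C@@H]1CC[C@@H](C)CC1=O | starting material
11 | benzyl (6R,7S,10R)-3-(benzyloxy)-10-methyl-4-oxo-7-(propan-2-yl)-1,5-dioxaspiro[5.5]undec-2-ene-2-carboxylate | CC(C)[C@@H]1CC[C@@H](C)C[C@]12OC(C(=O)OCc3ccccc3)=C(OCc3ccccc3)C(=O)O2 | intermediate
12 | (5E,6E)-3-(benzyloxy)-6-(hydroxymethylidene)-2-methoxy-5-{[3,4,5-tris(benzyloxy)phenyl]methylidene}cyclohexa-1,3-diene (photoenol of 6, OH and aryl outward) | COC1=C/C(=C\O)/C(=C/c2cc(OCc3ccccc3)c(OCc3ccccc3)c(OCc3ccccc3)c2)C=C1OCc1ccccc1 | intermediate (not isolated)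
13 | benzyl (1S,2S,3S,4R)-3,7-bis(benzyloxy)-4-hydroxy-6-methoxy-1-[3,4,5-tris(benzyloxy)phenyl]-1,2,3,4-tetrahydronaphthalene-2-carboxylate in which O-2 and the carbonyl carbon on C3 are closed to a cis-fused 1,3-dioxan-4-one through the spiro acetal carbon C1 of a (1R,2S,5R)-2-isopropyl-5-methylcyclohexane | COc1cc2c(cc1OCc1ccccc1)[C@H](c1cc(OCc3ccccc3)c(OCc3ccccc3)c(OCc3ccccc3)c1)[C@]4(C(=O)OCc3ccccc3)O[C@]5(C[C@H](C)CC[C@H]5C(C)C)OC(=O)[C@]4(OCc3ccccc3)[C@@H]2O | intermediate
14 | the (1S,2S,3S)-4-deoxy analogue of 13 (C4 = CH2), same spiro-dioxanone | COc1cc2c(cc1OCc1ccccc1)[C@H](c1cc(OCc3ccccc3)c(OCc3ccccc3)c(OCc3ccccc3)c1)[C@]4(C(=O)OCc3ccccc3)O[C@]5(C[C@H](C)CC[C@H]5C(C)C)OC(=O)[C@]4(OCc3ccccc3)C2 | intermediate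
15 | 2-benzyl hydrogen (1S,2S,3S)-3,7-bis(benzyloxy)-2-hydroxy-6-methoxy-1-[3,4,5-tris(benzyloxy)phenyl]-1,2,3,4-tetrahydronaphthalene-2,3-dicarboxylate | COc1cc2c(cc1OCc1ccccc1)[C@H](c1cc(OCc3ccccc3)c(OCc3ccccc3)c(OCc3ccccc3)c1)[C@@](O)(C(=O)OCc1ccccc1)[C@](OCc1ccccc1)(C(=O)O)C2 | intermediate
16 | benzyl (1S,2S,3R)-3,7-bis(benzyloxy)-2-hydroxy-3-(hydroxymethyl)-6-methoxy-1-[3,4,5-tris(benzyloxy)phenyl]-1,2,3,4-tetrahydronaphthalene-2-carboxylate | COc1cc2c(cc1OCc1ccccc1)[C@H](c1cc(OCc3ccccc3)c(OCc3ccccc3)c(OCc3ccccc3)c1)[C@@](O)(C(=O)OCc1ccccc1)[C@](OCc1ccccc1)(CO)C2 | intermediate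
17 | (1S,2S,3R)-2,3,7-trihydroxy-3-(hydroxymethyl)-6-methoxy-1-(3,4,5-trihydroxyphenyl)-1,2,3,4-tetrahydronaphthalene-2-carboxylic acid | COc1cc2c(cc1O)[C@H](c1cc(O)c(O)c(O)c1)[C@@](O)(C(=O)O)[C@](O)(CO)C2 | target

Total step count: 10. Longest linear sequence: 7 steps (steps 1, 3, 6, 7, 8, 9, 10; the branch through steps 4 and 5 is equally long).

Steps most likely to fail

Step 6. Interception of the short-lived photoenol by the hindered, tetrasubstituted dienophile may be too slow, so that the dienol keeps reverting while aldehyde and dioxinone are slowly consumed by other photoreactions. Some material may also leak into the other regio-orientation. The fallback separates diene generation from the cycloaddition. Setting out from 6, irradiation (365 nm) in benzene saturated with SO2 should trap the photoenol as the cyclic hydroxy sulfone 5-(benzyloxy)-1-hydroxy-6-methoxy-3-[3,4,5-tris(benzyloxy)phenyl]-1,3-dihydro-2-benzothiophene 2,2-dioxide F1. Heating F1 with 11 in toluene at 85 °C in the dark should extrude SO2 and release the same (E,E)-dienol slowly into a concentrated solution of the dienophile. The route is rejoined at 13.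

Step 5. Acid-mediated spiroacetalisation with the hindered, enolisable ketone may stall, and the acid may epimerise the isopropyl-bearing carbon of menthone before it is trapped. The fallback sets out from 9. Acetone, (CF3CO)2O and CF3CO2H should first give the unhindered dioxinone benzyl 5-(benzyloxy)-2,2-dimethyl-4-oxo-4H-1,3-dioxine-6-carboxylate F2. Heating F2 with 10 in toluene at 110 °C, with acetone distilled off, should exchange the ketone through the acylketene (retro-[4+2], then [4+2] with the menthone carbonyl) under neutral conditions. The route is rejoined at 11 after separation of the spiro epimers.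

Step 3. The benzylic zinc reagent may add to the formyl group of 2 or 6, or homocouple, in competition with cross-coupling. The fallback reverses the polarity and sets out from 2. Miyaura borylation (B2pin2, PdCl2(dppf), KOAc, dioxane, 90 °C) should give 4-(benzyloxy)-5-methoxy-2-(4,4,5,5-tetramethyl-1,3,2-dioxaborolan-2-yl)benzaldehyde F3. Suzuki–Miyaura coupling of F3 with benzylic chloride 4 (PdCl2(dppf), K2CO3, dioxane/H2O, 80 °C) tolerates the aldehyde and rejoins the route at 6.

Further compounds
F1 | step 6 | 5-(benzyloxy)-1-hydroxy-6-methoxy-3-[3,4,5-tris(benzyloxy)phenyl]-1,3-dihydro-2-benzothiophene 2,2-dioxide | COc1cc2c(cc1OCc1ccccc1)C(c1cc(OCc3ccccc3)c(OCc3ccccc3)c(OCc3ccccc3)c1)S(=O)(=O)C2O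
F2 | step 5 | benzyl 5-(benzyloxy)-2,2-dimethyl-4-oxo-4H-1,3-dioxine-6-carboxylate | CC1(C)OC(C(=O)OCc2ccccc2)=C(OCc2ccccc2)C(=O)O1
F3 | step 3 | 4-(benzyloxy)-5-methoxy-2-(4,4,5,5-tetramethyl-1,3,2-dioxaborolan-2-yl)benzaldehyde | COc1cc(C=O)c(B2OC(C)(C)C(C)(C)O2)cc1OCc1ccccc1
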